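The route rests on cutting the diaryl ether bond between the oxygen on ring B (the 1,3-disubstituted ring) and C3 of ring A (the monophenol ring), the carbon ortho to the C4 oxygen and meta to the C1 bridge. An intramolecular Ullmann etherification forms this bond and closes the 19-membered macrocycle in one operation. Its precursor 11 is an open-chain bis(bibenzyl) with exactly one free phenol (ring B) and one C-Br bond (ring A C3). The step exploits the adjacent C3/C4 pair of ring A: C4 carries its oxygen as OMe, and C3 a bromine that is bought in place and outlasts three iodide-selective couplings. Two hydroboration/Suzuki-Miyaura couplings deliver both bridges already saturated.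

Key step: step 5

Remark on the chemistry:
- Ring A is the monophenol ring (C1 bridge, C3 ether oxygen, C4 OH).
- Ring B is the 1,3-disubstituted ring.
- Ring C is the catechol ring (C1 bridge, C3 and C4 OH, C5 ether oxygen).
- Ring D is the 1,4-disubstituted ring.
- The target has no stereocentre and the 19-membered ring is taken as conformationally mobile, so no stereodescriptor is needed.

Step 1
Reactants: 1 4-ethenylphenyl acetate (4-acetoxystyrene); 2 2-bromo-4-iodo-1-methoxybenzene (2-bromo-4-iodoanisole)
Product: 5 4-[2-(3-bromo-4-methoxyphenyl)ethyl]phenol, via alkylborane 3 (not isolated), via aryl acetate 4 (not isolated)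
Conditions: 1, 9-BBN (1.1 equiv), THF, 0 °C to rt; then 2 (1.0 equiv), PdCl2(dppf) (3 mol %), 3 M aq NaOH (4 equiv), THF, 45 °C; aq NH4Cl work-up
Reagents that add atoms: none
Why: Anti-Markovnikov hydroboration with 9-BBN followed by B-alkyl Suzuki-Miyaura coupling should engage only the C-I bond of 2, because zerovalent palladium inserts into it far faster than into the hindered, electron-rich C-Br bond next to OMe, and the aqueous NaOH that drives transmetalation also saponifies the aryl acetate; no stereocentre is formed.

Step 2
Reactants: 6 3-iodo-4,5-dimethoxybenzaldehyde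
Product: 7 1-ethenyl-3-iodo-4,5-dimethoxybenzene (3-iodo-4,5-dimethoxystyrene)
Conditions: Ph3PCH3Br (1.3 equiv), KOtBu (1.25 equiv), THF, 0 °C to rt
Reagents that add atoms: methyltriphenylphosphonium bromide, [Br-].C[P+](c1ccccc1)(c1ccccc1)c1ccccc1
Why: Wittig methylenation of a non-enolisable aromatic aldehyde is reliable and leaves the aryl iodide and the methyl ethers untouched; no stereocentre is formed.

Step 3
Reactants: 5 4-[2-(3-bromo-4-methoxyphenyl)ethyl]phenol; 7 1-ethenyl-3-iodo-4,5-dimethoxybenzene
Product: 8 1-{4-[2-(3-bromo-4-methoxyphenyl)ethyl]phenoxy}-5-ethenyl-2,3-dimethoxybenzene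
Conditions: 7 (1.2 equiv), CuI (10 mol %), picolinic acid (20 mol %), K3PO4 (2 equiv), BHT (trace), DMSO, 80 °C, Ar
Reagents that add atoms: none
Why: Ligand-accelerated Ullmann diaryl ether coupling should take place at the C-I bond of 7, which monovalent copper activates at a temperature where the ortho-methoxy C-Br bond of 5 stays intact, while the vinyl group is a spectator under these weakly basic conditions.

Step 4
Reactants: 8 1-{4-[2-(3-bromo-4-methoxyphenyl)ethyl]phenoxy}-5-ethenyl-2,3-dimethoxybenzene; 9 3-iodophenol
Product: 11 3-{2-[3-{4-[2-(3-bromo-4-methoxyphenyl)ethyl]phenoxy}-4,5-dimethoxyphenyl]ethyl}phenol, via alkylborane 10 (not isolated)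
Conditions: 8, 9-BBN (1.2 equiv), THF, 0 °C to rt; then 9 (1.3 equiv), PdCl2(dppf) (3 mol %), 3 M aq NaOH (4 equiv), THF, 40 °C; aq NH4Cl work-up
Reagents that add atoms: none
Why: The same hydroboration and B-alkyl Suzuki-Miyaura sequence installs the second bridge at the saturated level, the external aryl iodide 9 used in excess outcompeting the hindered internal C-Br bond for zerovalent palladium, and the free phenol of 9 is simply carried as its phenoxide.

Step 5
Reactants: 11 3-{2-[3-{4-[2-(3-bromo-4-methoxyphenyl)ethyl]phenoxy}-4,5-dimethoxyphenyl]ethyl}phenol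
Product: 12 tri-O-methyl ether of the target macrocycle (OMe at ring A C4 and at ring C C3 and C4)
Conditions: CuI (50 mol %), N,N-dimethylglycine (1 equiv), Cs2CO3 (3 equiv), 1,4-dioxane, 100 °C, Ar; 11 added by syringe pump over 24 h, final 0.003 M
Reagents that add atoms: none
Why: Cs2CO3 turns the ring B phenol into its phenoxide, which binds dimethylglycinate-ligated monovalent copper; oxidative addition of the ring A C3-Br bond should give a trivalent copper aryl aryloxide, and reductive elimination forges the O-C3 bond and returns monovalent copper. The closest known reaction type is the intramolecular Ullmann diaryl ether macrocyclisation of a 3-bromo-4-methoxyphenyl unit with a remote phenol, established for diaryl ether heptanoids and related cyclophanes. The one ring closed is the 19-membered macrocycle (shortest path through three 1,3-phenylene units, one 1,4-phenylene unit, two CH2CH2 bridges and two oxygens), closed end to end by ipso substitution at an sp2 carbon. No stereocentre is formed and the ring is large enough that no stable planar-chiral conformer is expected. Chemoselectivity is built into 11, which holds one O-H and one C-halogen bond only, all other oxygens being methyl or diaryl ethers, so the only competing channels are intermolecular etherification, held back by pseudo-high dilution, and hydrodebromination, held back by a dry degassed medium. Site selectivity is fixed by the bromine at ring A C3, and the two flexible CH2CH2 bridges let the chain fold so that its ends meet without strain and without any activating group that would have to be removed afterwards.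

Step 6
Reactants: 12 tri-O-methyl ether of the target macrocycle
Product: 13 target CNP0495401.0 (macrocyclic bis(bibenzyl) with OH at ring A C4 and at ring C C3 and C4)
Conditions: BBr3 (8 equiv), CH2Cl2, -78 °C to rt, Ar; then H2O, 0 °C
Reagents that add atoms: none
Why: BBr3 demethylation proceeds by Lewis acid coordination to each OMe oxygen and bromide attack at the methyl carbon, which the two diaryl ether oxygens cannot undergo because they carry only sp2 carbons, so all three phenols should be released in one operation.

Compound list
1 | 4-ethenylphenyl acetate (4-acetoxystyrene) | CC(=O)Oc1ccc(C=C)cc1 | starting material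
2 | 2-bromo-4-iodo-1-methoxybenzene (2-bromo-4-iodoanisole) | COc1ccc(I)cc1Br | starting material
3 | 4-[2-(9-borabicyclo[3.3.1]nonan-9-yl)ethyl]phenyl acetate | CC(=O)Oc1ccc(CCB2C3CCCC2CCC3)cc1 | intermediate
4 | 4-[2-(3-bromo-4-methoxyphenyl)ethyl]phenyl acetate | CC(=O)Oc1ccc(CCc2ccc(OC)c(Br)c2)cc1 | intermediate
5 | 4-[2-(3-bromo-4-methoxyphenyl)ethyl]phenol | Oc1ccc(CCc2ccc(OC)c(Br)c2)cc1 | intermediate
6 | 3-iodo-4,5-dimethoxybenzaldehyde | COc1cc(C=O)cc(I)c1OC | starting material
7 | 1-ethenyl-3-iodo-4,5-dimethoxybenzene | COc1cc(C=C)cc(I)c1OC | intermediate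
8 | 1-{4-[2-(3-bromo-4-methoxyphenyl)ethyl]phenoxy}-5-ethenyl-2,3-dimethoxybenzene | COc1cc(C=C)cc(Oc2ccc(CCc3ccc(OC)c(Br)c3)cc2)c1OC | intermediate
9 | 3-iodophenol | Oc1cccc(I)c1 | starting material
10 | 9-{2-[3-{4-[2-(3-bromo-4-methoxyphenyl)ethyl]phenoxy}-4,5-dimethoxyphenyl]ethyl}-9-borabicyclo[3.3.1]nonane | COc1cc(CCB2C3CCCC2CCC3)cc(Oc2ccc(CCc3ccc(OC)c(Br)c3)cc2)c1OC | intermediate
11 | 3-{2-[3-{4-[2-(3-bromo-4-methoxyphenyl)ethyl]phenoxy}-4,5-dimethoxyphenyl]ethyl}phenol | COc1cc(CCc2cccc(O)c2)cc(Oc2ccc(CCc3ccc(OC)c(Br)c3)cc2)c1OC | intermediate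
12 | tri-O-methyl ether of the target macrocycle (OMe at ring A C4, ring C C3 and C4) | COc1ccc2cc1Oc1cccc(c1)CCc1cc(OC)c(OC)c(c1)Oc1ccc(cc1)CC2 | intermediate
13 | CNP0495401.0, macrocyclic bis(bibenzyl) triol | Oc1ccc2cc1Oc1cccc(c1)CCc1cc(O)c(O)c(c1)Oc1ccc(cc1)CC2 | target

Total step count: 6. Longest linear sequence: 5 steps (1, 3, 4, 5, 6; the branch through step 2 is equally long).

Steps most likely to fail

**Step 5 (key step).**
- Intermolecular etherification may outrun ring closure and build linear and cyclic oligomers.
- Slow oxidative addition at the electron-rich C-Br bond may leave time for hydrodebromination.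
- The fallback sets out from 11 and comes back at 12, and it inverts the polarity of ring A.
- Miyaura borylation of 11 (B2pin2, PdCl2(dppf), KOAc, dioxane, 80 °C) should give 3-{2-[3-(4-{2-[4-methoxy-3-(4,4,5,5-tetramethyl-1,3,2-dioxaborolan-2-yl)phenyl]ethyl}phenoxy)-4,5-dimethoxyphenyl]ethyl}phenol F1.
- A Chan-Lam-Evans coupling (Cu(OAc)2, pyridine, 4 Å molecular sieves, air, MeCN, 0.002 M, 40 °C) should then join the ring B oxygen to the same ring A carbon.
- This oxidative pathway starts from divalent copper and passes through trivalent copper near room temperature, where dilution can be pushed further.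

**Step 3.**
- Discrimination between iodide and bromide at copper may erode. The phenoxide of 5 would then also attack the ring A C-Br bond of a second molecule.
- The styrene may polymerise on long heating.
- The fallback sets out from 6 and comes back at 8. It makes the first ether before any C-Br bond exists.
- Aldehyde 6 is coupled under the same copper catalysis with an excess of purchased 4,4'-(ethane-1,2-diyl)diphenol (Oc1ccc(CCc2ccc(O)cc2)cc1). This should give 3-{4-[2-(4-hydroxyphenyl)ethyl]phenoxy}-4,5-dimethoxybenzaldehyde F2.
- NBS (1 equiv, MeCN, 0 °C) should brominate ortho to the only free phenol. Its para position is blocked, and ring C is deactivated by the formyl group. The product is 3-{4-[2-(3-bromo-4-hydroxyphenyl)ethyl]phenoxy}-4,5-dimethoxybenzaldehyde F3.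
- MeI and K2CO3 in acetone give 3-{4-[2-(3-bromo-4-methoxyphenyl)ethyl]phenoxy}-4,5-dimethoxybenzaldehyde F4.
- Wittig methylenation as in step 2 gives 8. Steps 1 and 2 are then not needed.

**Step 4.**
- Palladium may insert into the internal C-Br bond of the alkylborane and start oligomerisation.
- Beta-hydride elimination or slow transmetalation may erode the coupling.
- The fallback sets out from 8 and comes back at 11. It forms the bridge at the alkene level.
- A ligand-free Heck reaction of 8 with 9 (Pd(OAc)2, Bu4NCl, NaHCO3, DMF, 60 °C) uses conditions under which electron-rich aryl bromides are inert. It should give 3-[(E)-2-(3-{4-[2-(3-bromo-4-methoxyphenyl)ethyl]phenoxy}-4,5-dimethoxyphenyl)ethenyl]phenol F5.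
- Diimide reduction (p-toluenesulfonyl hydrazide, NaOAc, DME/H2O, reflux) saturates the stilbene without touching the C-Br bond and gives 11.

Further compounds
F1 | step 5 | 3-{2-[3-(4-{2-[4-methoxy-3-(4,4,5,5-tetramethyl-1,3,2-dioxaborolan-2-yl)phenyl]ethyl}phenoxy)-4,5-dimethoxyphenyl]ethyl}phenol | COc1cc(CCc2cccc(O)c2)cc(Oc2ccc(CCc3ccc(OC)c(B4OC(C)(C)C(C)(C)O4)c3)cc2)c1OC
F2 | step 3 | 3-{4-[2-(4-hydroxyphenyl)ethyl]phenoxy}-4,5-dimethoxybenzaldehyde | COc1cc(C=O)cc(Oc2ccc(CCc3ccc(O)cc3)cc2)c1OC
F3 | step 3 | 3-{4-[2-(3-bromo-4-hydroxyphenyl)ethyl]phenoxy}-4,5-dimethoxybenzaldehyde | COc1cc(C=O)cc(Oc2ccc(CCc3ccc(O)c(Br)c3)cc2)c1OC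
F4 | step 3 | 3-{4-[2-(3-bromo-4-methoxyphenyl)ethyl]phenoxy}-4,5-dimethoxybenzaldehyde | COc1cc(C=O)cc(Oc2ccc(CCc3ccc(OC)c(Br)c3)cc2)c1OC
F5 | step 4 | 3-[(E)-2-(3-{4-[2-(3-bromo-4-methoxyphenyl)ethyl]phenoxy}-4,5-dimethoxyphenyl)ethenyl]phenol | COc1cc(/C=C/c2cccc(O)c2)cc(Oc2ccc(CCc3ccc(OC)c(Br)c3)cc2)c1OC
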